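A direct plan would keep ring A as a bought ring. The enantioenriched cyclohexene ester A1 would be annulated under Lewis acid with the alkoxycyclobutanone A2 to the cis-octalenone A3. The side chain would then be joined by alkylating the C9 enolate of A3 with the chiral C6 triflate A4, and conjugate reduction, methylenation and deprotections would finish the synthesis.
Weak step, the ring B annulation of A1 with A2: an intermolecular capture of an unactivated trisubstituted alkene by a ring-opened cyclobutanone would be without close precedent. It would have to beat proton loss and lactonisation, and its facial control would rest on telling CH3 from CO2Me on the neighbouring quaternary carbon.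
Weak step, the enolate alkylation with A4: a hindered enolate carbon next to the quaternary C10 would have to displace a primary triflate that can eliminate. C9 would be set only by kinetic face selection at an epimerisable centre.
Weak stretch, run-up and protecting groups: about five steps to A1 and five to shorten a C10 chiral-pool alcohol by one carbon to A4 would build two small fragments. Silylation, ester cleavage, desilylation and reacetylation would add four operations that form no skeletal bond.

Retrosynthetic overview (labdane numbering: ring A = C1–C5 and C10, ring B = C5–C10, C17 on C8, C18 and C19 on C4, C20 on C10):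
1. The target is cut at C5–C10 and C8–C9. Both bonds come from one intramolecular Diels–Alder reaction of an open-chain (E)-vinylallene (C5=C6–C7=C8=C17), tethered through C4–C3–C2–C1(=O) to an (E)-α-methyl enone (C9=C10). The cycloaddition closes ring B and, as the tether ring, ring A in the same event.
2. The feature that invites this is the cis (5β-H) ring fusion between the quaternary C4 and C10, next to C9. The endo mode gives the cis fusion, the enone geometry gives C9 relative to C10, the preset C4 picks the diene face, and the allene terminus is the future C8=C17 methylene.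
3. The precursor is made in a line from whole (R)-linalool (C1, C9–C16 and C20; its oxidised methyl is C1), a vinyl unit (C2, C3), a formylpropanoate joined by enantioselective Michael addition (C4, C5, C18, C19), iodoform (C6) and an allenyl unit (C7, C8, C17).
4. After the key step only a 1,4-hydroboration with γ-protonation, acetylation and deletion of the C1 carbonyl remain. No ring is built onto a preformed ring, the side chain is never attached by enolate alkylation, and the chiral-pool alcohol is used whole.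

Key step: step 9

Remark on the chemistry: the sense of induction of the Michael catalyst in step 6 cannot be predicted with certainty, so the pseudo-enantiomer that gives the 2S adduct is identified in a calibration run.

Step 1
Reactants: 1 (3R)-3,7-dimethylocta-1,6-dien-3-ol [(R)-linalool]
Product: 2 tert-butyl{[(3R)-3,7-dimethylocta-1,6-dien-3-yl]oxy}dimethylsilane
Conditions: tBuMe2SiOTf, 2,6-lutidine, CH2Cl2, 0 °C
Reagents that add atoms: tert-butyldimethylsilyl trifluoromethanesulfonate, CC(C)(C)[Si](C)(C)OS(=O)(=O)C(F)(F)F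
Why: Silyl triflate silylation protects the hindered tertiary allylic alcohol so that it cannot add to the enones made later (oxa-Michael addition), and the C13 stereocentre from the chiral pool is untouched.

Step 2
Reactants: 2 tert-butyl{[(3R)-3,7-dimethylocta-1,6-dien-3-yl]oxy}dimethylsilane
Product: 3 (2E,6R)-6-{[tert-butyl(dimethyl)silyl]oxy}-2,6-dimethylocta-2,7-dienal
Conditions: SeO2 (1.2 equiv), 1,4-dioxane, 75 °C
Reagents that add atoms: selenium dioxide, O=[Se]=O
Why: Riley allylic oxidation (ene reaction, then 2,3-sigmatropic shift) attacks the (E)-methyl group of the trisubstituted alkene, the vinyl group having no allylic hydrogen, and gives the (E)-enal whose aldehyde carbon becomes C1.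

Step 3
Reactants: 3 (2E,6R)-6-{[tert-butyl(dimethyl)silyl]oxy}-2,6-dimethylocta-2,7-dienal
Product: 4 (4E,8R)-8-{[tert-butyl(dimethyl)silyl]oxy}-4,8-dimethyldeca-1,4,9-trien-3-ol (both C3 epimers)
Conditions: CH2=CHMgBr (1.2 equiv), THF, −78 °C; sat. aq. NH4Cl
Reagents that add atoms: vinylmagnesium bromide, C=C[Mg]Br
Why: Grignard 1,2-addition to the enal at low temperature brings in C2 and C3, and the new carbinol centre is of no consequence because it is oxidised in step 4.

Step 4
Reactants: 4 (4E,8R)-8-{[tert-butyl(dimethyl)silyl]oxy}-4,8-dimethyldeca-1,4,9-trien-3-ol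
Product: 5 (4E,8R)-8-{[tert-butyl(dimethyl)silyl]oxy}-4,8-dimethyldeca-1,4,9-trien-3-one
Conditions: MnO2 (activated, 15 equiv), CH2Cl2, 23 °C; used at once
Reagents that add atoms: none
Why: MnO2 oxidation of the doubly allylic alcohol under neutral conditions gives the cross-conjugated dienone, in which the unsubstituted vinyl ketone is the only reactive Michael acceptor.

Step 5
Reactants: 6 ethyl 2-methyl-3-oxopropanoate; 7 2-(trimethylsilyl)ethan-1-ol
Product: 8 2-(trimethylsilyl)ethyl 2-methyl-3-oxopropanoate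
Conditions: DMAP (10 mol%), toluene, 110 °C, ethanol distilled off
Reagents that add atoms: none
Why: DMAP-catalysed transesterification of a β-oxo ester (through the acylketene) exchanges ethyl for the fluoride-labile 2-(trimethylsilyl)ethyl group, and the enolisable α-carbon carries no fixed stereocentre.

Step 6
Reactants: 5 (4E,8R)-8-{[tert-butyl(dimethyl)silyl]oxy}-4,8-dimethyldeca-1,4,9-trien-3-one; 8 2-(trimethylsilyl)ethyl 2-methyl-3-oxopropanoate
Product: 9 2-(trimethylsilyl)ethyl (2S,6E,10R)-10-{[tert-butyl(dimethyl)silyl]oxy}-2-formyl-2,6,10-trimethyl-5-oxododeca-6,11-dienoate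
Conditions: 9-epi-quinidine- or 9-epi-quinine-derived N-[3,5-bis(trifluoromethyl)phenyl]thiourea (10 mol%, the pseudo-enantiomer chosen for 2S), toluene, −20 °C
Reagents that add atoms: none
Why: Organocatalytic enantioselective Michael addition of an α-substituted 1,3-dicarbonyl donor to a vinyl ketone: the bifunctional cinchona thiourea binds the enol and the enone, only the unsubstituted vinyl terminus reacts, and the catalyst sets the quaternary stereocentre C4 as S.

Step 7
Reactants: 9 2-(trimethylsilyl)ethyl (2S,6E,10R)-10-{[tert-butyl(dimethyl)silyl]oxy}-2-formyl-2,6,10-trimethyl-5-oxododeca-6,11-dienoate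
Product: 10 2-(trimethylsilyl)ethyl (2S,6E,10R)-10-{[tert-butyl(dimethyl)silyl]oxy}-2-[(E)-2-iodoethenyl]-2,6,10-trimethyl-5-oxododeca-6,11-dienoate
Conditions: CrCl2 (6 equiv), CHI3 (2 equiv), THF, 0 to 23 °C
Reagents that add atoms: iodoform, IC(I)I
Why: Takai iodo-olefination with the geminal dichromium reagent converts the non-enolisable aldehyde chemoselectively (ketone and esters untouched) into the (E)-vinyl iodide, which adds C6 and fixes the E geometry of C5=C6.

Step 8
Reactants: 10 2-(trimethylsilyl)ethyl (2S,6E,10R)-10-{[tert-butyl(dimethyl)silyl]oxy}-2-[(E)-2-iodoethenyl]-2,6,10-trimethyl-5-oxododeca-6,11-dienoate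
Product: 11 2-(trimethylsilyl)ethyl (2S,6E,10R)-10-{[tert-butyl(dimethyl)silyl]oxy}-2,6,10-trimethyl-5-oxo-2-[(1E)-penta-1,3,4-trien-1-yl]dodeca-6,11-dienoate
Conditions: Bu3SnCH=C=CH2 (1.3 equiv), Pd2(dba)3 (2.5 mol%), AsPh3 (20 mol%), DMF, 23 °C, dark; used at once
Reagents that add atoms: tributyl(propa-1,2-dien-1-yl)stannane, C=C=C[Sn](CCCC)(CCCC)CCCC
Why: Stille coupling of the vinyl iodide with the allenylstannane keeps the alkene geometry and transfers the allenyl group (C7, C8, C17) to give the (E)-vinylallene, which is kept at room temperature to hold back cyclisation.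

Step 9
Reactants: 11 2-(trimethylsilyl)ethyl (2S,6E,10R)-10-{[tert-butyl(dimethyl)silyl]oxy}-2,6,10-trimethyl-5-oxo-2-[(1E)-penta-1,3,4-trien-1-yl]dodeca-6,11-dienoate
Product: 12 2-(trimethylsilyl)ethyl (1S,4aR,5S,8aS)-5-[(3R)-3-{[tert-butyl(dimethyl)silyl]oxy}-3-methylpent-4-en-1-yl]-1,4a-dimethyl-6-methylidene-4-oxo-1,2,3,4,4a,5,6,8a-octahydronaphthalene-1-carboxylate
Conditions: toluene (0.01 M), BHT (5 mol%), 90 °C
Reagents that add atoms: none
Why: Thermal intramolecular Diels–Alder reaction in which the s-cis vinylallene (C5=C6–C7=C8) adds suprafacially to the (E)-α-methyl enone (C9=C10) in a concerted, asynchronous [4+2] through the endo transition state, with the tether carbonyl C1 under the diene. The closest known reaction types are the cis-selective cycloadditions of 1,7,9-decatrien-3-ones and the Diels–Alder reactions of vinylallenes, which give 3-methylenecyclohexenes. Ring B is closed by the cycloaddition itself (bonds C5–C10 and C8–C9) and ring A closes as the tether ring when the fusion bond C5–C10 forms across the four-atom bridge C4–C3–C2–C1. C9 and C10 follow from the E geometry of the enone (C20 methyl cis to the C11 chain), and the cis fusion (H5 cis to the C20 methyl) follows from the endo mode, in which both dienophile substituents point away from the diene and from the allene hydrogen. The diene face is chosen by C4: in the chair-like tether the ester should take the pseudo-axial site syn to the C20 methyl and the C18 methyl the pseudo-equatorial one, because the other face would force a methyl–methyl 1,3-diaxial contact. The step needs endo over exo selectivity and one diene face; the E vinyl iodide geometry puts C4 on the outside of the diene, C4 has no hydrogen for a 1,5-shift, the strained allene should allow reaction at 90 °C without a Lewis acid, and C8 stays sp2 so that the C8=C17 bond is already in place.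

Step 10
Reactants: 12 2-(trimethylsilyl)ethyl (1S,4aR,5S,8aS)-5-[(3R)-3-{[tert-butyl(dimethyl)silyl]oxy}-3-methylpent-4-en-1-yl]-1,4a-dimethyl-6-methylidene-4-oxo-1,2,3,4,4a,5,6,8a-octahydronaphthalene-1-carboxylate
Product: 14 (1S,4aR,5S,8aS)-5-[(3R)-3-hydroxy-3-methylpent-4-en-1-yl]-1,4a-dimethyl-6-methylidene-4-oxodecahydronaphthalene-1-carboxylic acid, via allylboronate 13 (not isolated)
Conditions: Ni(cod)2 (5 mol%), PCy3 (5 mol%), HBpin (1.2 equiv), toluene, 23 °C; then Bu4NF·3H2O (8 equiv), THF, 50 °C; 1 M aq. HCl to pH 4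
Reagents that add atoms: none
Why: Nickel-catalysed 1,4-hydroboration is specific for the conjugated diene (hydrogen to C6, boron to the terminal C17), and fluoride-mediated protodeboronation of the allylboronate delivers the proton to the γ-carbon C7 (SE2′), which removes the ring alkene, leaves the exocyclic C8=C17 bond and spares the vinyl group; the same fluoride cleaves the silyl ether and the 2-(trimethylsilyl)ethyl ester.

Step 11
Reactants: 14 (1S,4aR,5S,8aS)-5-[(3R)-3-hydroxy-3-methylpent-4-en-1-yl]-1,4a-dimethyl-6-methylidene-4-oxodecahydronaphthalene-1-carboxylic acid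
Product: 16 (1S,4aR,5S,8aS)-5-[(3R)-3-(acetyloxy)-3-methylpent-4-en-1-yl]-1,4a-dimethyl-6-methylidene-4-oxodecahydronaphthalene-1-carboxylic acid, via mixed anhydride 15 (not isolated)
Conditions: Ac2O (5 equiv), DMAP (0.3 equiv), Et3N, CH2Cl2, 35 °C; then sat. aq. NaHCO3, THF, 23 °C; acidify to pH 4
Reagents that add atoms: acetic anhydride, CC(=O)OC(C)=O
Why: DMAP-catalysed acylation acetylates the tertiary allylic alcohol with retention at C13, and the mixed anhydride formed at the carboxyl group is hydrolysed at its unhindered acetyl carbonyl in the bicarbonate work-up.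

Step 12
Reactants: 16 (1S,4aR,5S,8aS)-5-[(3R)-3-(acetyloxy)-3-methylpent-4-en-1-yl]-1,4a-dimethyl-6-methylidene-4-oxodecahydronaphthalene-1-carboxylic acid
Product: 18 (1S,4aR,5S,8aS)-5-[(3R)-3-(acetyloxy)-3-methylpent-4-en-1-yl]-1,4a-dimethyl-6-methylidenedecahydronaphthalene-1-carboxylic acid, via tosylhydrazone 17 (not isolated)
Conditions: TsNHNH2 (1.3 equiv), EtOH, 60 °C; then catecholborane (3 equiv), CHCl3, 0 °C; NaOAc·3H2O, 60 °C
Reagents that add atoms: none
Why: Caglioti-type deoxygenation: the tosylhydrazone is reduced by catecholborane and the derived diazene loses sulfinate and dinitrogen to leave the C1 methylene under near-neutral conditions that spare the acetate, the acid and both alkenes, with no stereocentre affected.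

**Compound list**

1 | (3R)-3,7-dimethylocta-1,6-dien-3-ol [(R)-linalool] | C=C[C@@](C)(CCC=C(C)C)O | starting material
2 | tert-butyl{[(3R)-3,7-dimethylocta-1,6-dien-3-yl]oxy}dimethylsilane | C=C[C@@](C)(CCC=C(C)C)O[Si](C)(C)C(C)(C)C | intermediate
3 | (2E,6R)-6-{[tert-butyl(dimethyl)silyl]oxy}-2,6-dimethylocta-2,7-dienal | O=C/C(C)=C/CC[C@](C)(C=C)O[Si](C)(C)C(C)(C)C | intermediate
4 | (4E,8R)-8-{[tert-butyl(dimethyl)silyl]oxy}-4,8-dimethyldeca-1,4,9-trien-3-ol (both C3 epimers) | C=CC(O)/C(C)=C/CC[C@](C)(C=C)O[Si](C)(C)C(C)(C)C | intermediate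
5 | (4E,8R)-8-{[tert-butyl(dimethyl)silyl]oxy}-4,8-dimethyldeca-1,4,9-trien-3-one | C=CC(=O)/C(C)=C/CC[C@](C)(C=C)O[Si](C)(C)C(C)(C)C | intermediate
6 | ethyl 2-methyl-3-oxopropanoate | CCOC(=O)C(C)C=O | starting material
7 | 2-(trimethylsilyl)ethan-1-ol | OCC[Si](C)(C)C | starting material
8 | 2-(trimethylsilyl)ethyl 2-methyl-3-oxopropanoate | O=CC(C)C(=O)OCC[Si](C)(C)C | intermediate
9 | 2-(trimethylsilyl)ethyl (2S,6E,10R)-10-{[tert-butyl(dimethyl)silyl]oxy}-2-formyl-2,6,10-trimethyl-5-oxododeca-6,11-dienoate | O=C[C@](C)(CCC(=O)/C(C)=C/CC[C@](C)(C=C)O[Si](C)(C)C(C)(C)C)C(=O)OCC[Si](C)(C)C | intermediate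
10 | 2-(trimethylsilyl)ethyl (2S,6E,10R)-10-{[tert-butyl(dimethyl)silyl]oxy}-2-[(E)-2-iodoethenyl]-2,6,10-trimethyl-5-oxododeca-6,11-dienoate | I/C=C/[C@](C)(CCC(=O)/C(C)=C/CC[C@](C)(C=C)O[Si](C)(C)C(C)(C)C)C(=O)OCC[Si](C)(C)C | intermediate
11 | 2-(trimethylsilyl)ethyl (2S,6E,10R)-10-{[tert-butyl(dimethyl)silyl]oxy}-2,6,10-trimethyl-5-oxo-2-[(1E)-penta-1,3,4-trien-1-yl]dodeca-6,11-dienoate | C=C=C/C=C/[C@](C)(CCC(=O)/C(C)=C/CC[C@](C)(C=C)O[Si](C)(C)C(C)(C)C)C(=O)OCC[Si](C)(C)C | intermediate
12 | 2-(trimethylsilyl)ethyl (1S,4aR,5S,8aS)-5-[(3R)-3-{[tert-butyl(dimethyl)silyl]oxy}-3-methylpent-4-en-1-yl]-1,4a-dimethyl-6-methylidene-4-oxo-1,2,3,4,4a,5,6,8a-octahydronaphthalene-1-carboxylate | C=C[C@@](C)(CC[C@H]1C(=C)C=C[C@H]2[C@]1(C)C(=O)CC[C@]2(C)C(=O)OCC[Si](C)(C)C)O[Si](C)(C)C(C)(C)C | intermediate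
13 | 2-(trimethylsilyl)ethyl (1S,4aR,5S,8aS)-5-[(3R)-3-{[tert-butyl(dimethyl)silyl]oxy}-3-methylpent-4-en-1-yl]-1,4a-dimethyl-4-oxo-6-[(4,4,5,5-tetramethyl-1,3,2-dioxaborolan-2-yl)methyl]-1,2,3,4,4a,5,8,8a-octahydronaphthalene-1-carboxylate | C=C[C@@](C)(CC[C@H]1C(CB2OC(C)(C)C(C)(C)O2)=CC[C@H]3[C@]1(C)C(=O)CC[C@]3(C)C(=O)OCC[Si](C)(C)C)O[Si](C)(C)C(C)(C)C | intermediate
14 | (1S,4aR,5S,8aS)-5-[(3R)-3-hydroxy-3-methylpent-4-en-1-yl]-1,4a-dimethyl-6-methylidene-4-oxodecahydronaphthalene-1-carboxylic acid | C=C[C@@](C)(CC[C@H]1C(=C)CC[C@H]2[C@]1(C)C(=O)CC[C@]2(C)C(=O)O)O | intermediate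
15 | acetic (1S,4aR,5S,8aS)-5-[(3R)-3-(acetyloxy)-3-methylpent-4-en-1-yl]-1,4a-dimethyl-6-methylidene-4-oxodecahydronaphthalene-1-carboxylic anhydride | C=C[C@@](C)(CC[C@H]1C(=C)CC[C@H]2[C@]1(C)C(=O)CC[C@]2(C)C(=O)OC(C)=O)OC(C)=O | intermediate
16 | (1S,4aR,5S,8aS)-5-[(3R)-3-(acetyloxy)-3-methylpent-4-en-1-yl]-1,4a-dimethyl-6-methylidene-4-oxodecahydronaphthalene-1-carboxylic acid | C=C[C@@](C)(CC[C@H]1C(=C)CC[C@H]2[C@]1(C)C(=O)CC[C@]2(C)C(=O)O)OC(C)=O | intermediate
17 | (1S,4aR,5S,8aS)-5-[(3R)-3-(acetyloxy)-3-methylpent-4-en-1-yl]-1,4a-dimethyl-6-methylidene-4-{2-[(4-methylphenyl)sulfonyl]hydrazinylidene}decahydronaphthalene-1-carboxylic acid | C=C[C@@](C)(CC[C@H]1C(=C)CC[C@H]2[C@]1(C)C(=NNS(=O)(=O)c3ccc(C)cc3)CC[C@]2(C)C(=O)O)OC(C)=O | intermediate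
18 | (1S,4aR,5S,8aS)-5-[(3R)-3-(acetyloxy)-3-methylpent-4-en-1-yl]-1,4a-dimethyl-6-methylidenedecahydronaphthalene-1-carboxylic acid | C=C[C@@](C)(CC[C@H]1C(=C)CC[C@H]2[C@]1(C)CCC[C@]2(C)C(=O)O)OC(C)=O | target

Total step count: 12. Longest linear sequence: 11 steps (steps 1–4 and 6–12).

Steps most likely to fail:

Step 9 (intramolecular Diels–Alder reaction). The exo transition state (trans-fused octalone) or addition to the other diene face (wrong configuration at C5, C9 and C10 relative to C4) may compete, and the vinylallene may oligomerise before it cyclises. Fallback: the relay from C4 is redesigned with the smallest possible C19 group, a nitrile, which should take the pseudo-axial site next to the C20 methyl much more readily than a methyl group. The fallback sets out from dienone 5. Michael addition of 2-methyl-3-oxopropanenitrile under the catalysis of step 6, with the appropriate pseudo-enantiomer, would give the formyl nitrile F1 (2R, the same spatial arrangement as in 9; the descriptor changes because formyl outranks cyano). Takai olefination would give the vinyl iodide F2, allenyl Stille coupling the vinylallene F3, and cycloaddition at 90 °C the cyano octalone F4. Hydroboration and fluoride treatment as in step 10 would give the hydroxy keto nitrile F5, and hydrolysis of the hindered nitrile (KOH, ethylene glycol, 160 °C, then acid) would bring the route back at hydroxy keto acid 14.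

Step 6 (enantioselective Michael addition). Incomplete enantiocontrol at C4 would be carried through the cycloaddition as diastereomers that differ from the wanted series only in the remote C13 centre and would be very hard to separate; retro-Claisen loss of the formyl group is a second risk. Fallback: auxiliary control instead of catalyst control, setting out from β-oxo ester 8. Condensation with (1S)-1-phenylethanamine (toluene, azeotropic removal of water) would give the chiral enamino ester F6. Its aza-ene type Michael addition to dienone 5 (THF, 40 °C) would give the imine F7, and hydrolysis with aqueous acetic acid would bring the route back at aldehyde 9. The enantiomer of the amine would be chosen to give the 2S sense.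

Step 10 (diene to exocyclic alkene). Boron may be delivered with the wrong regiochemistry, or the proton may go to the α-carbon C17 instead of C7, which would leave the ring double bond at C7=C8; the nickel hydride may also reduce the C1 ketone. Fallback: a tin-based sequence with Brønsted-acid proton delivery, setting out from cycloadduct 12. Palladium-catalysed 1,4-hydrostannation (Bu3SnH, Pd(PPh3)4, THF, 0 °C), which leaves isolated alkenes alone, would give the allylstannane F8. Protodestannylation with acetic acid (SE2′ attack of the proton at C7 of the neutral stannane) would give the silyl-protected exocyclic alkene F9, and Bu4NF (THF, 50 °C, then acid) would bring the route back at hydroxy keto acid 14.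

Further compounds

F1 | step 9 | (2R,6E,10R)-10-{[tert-butyl(dimethyl)silyl]oxy}-2-formyl-2,6,10-trimethyl-5-oxododeca-6,11-dienenitrile | O=C[C@](C)(CCC(=O)/C(C)=C/CC[C@](C)(C=C)O[Si](C)(C)C(C)(C)C)C#N
F2 | step 9 | (2S,6E,10R)-10-{[tert-butyl(dimethyl)silyl]oxy}-2-[(E)-2-iodoethenyl]-2,6,10-trimethyl-5-oxododeca-6,11-dienenitrile | I/C=C/[C@](C)(CCC(=O)/C(C)=C/CC[C@](C)(C=C)O[Si](C)(C)C(C)(C)C)C#N
F3 | step 9 | (2S,6E,10R)-10-{[tert-butyl(dimethyl)silyl]oxy}-2,6,10-trimethyl-5-oxo-2-[(1E)-penta-1,3,4-trien-1-yl]dodeca-6,11-dienenitrile | C=C=C/C=C/[C@](C)(CCC(=O)/C(C)=C/CC[C@](C)(C=C)O[Si](C)(C)C(C)(C)C)C#N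
F4 | step 9 | (1S,4aR,5S,8aR)-5-[(3R)-3-{[tert-butyl(dimethyl)silyl]oxy}-3-methylpent-4-en-1-yl]-1,4a-dimethyl-6-methylidene-4-oxo-1,2,3,4,4a,5,6,8a-octahydronaphthalene-1-carbonitrile | C=C[C@@](C)(CC[C@H]1C(=C)C=C[C@H]2[C@]1(C)C(=O)CC[C@]2(C)C#N)O[Si](C)(C)C(C)(C)C
F5 | step 9 | (1S,4aR,5S,8aR)-5-[(3R)-3-hydroxy-3-methylpent-4-en-1-yl]-1,4a-dimethyl-6-methylidene-4-oxodecahydronaphthalene-1-carbonitrile | C=C[C@@](C)(CC[C@H]1C(=C)CC[C@H]2[C@]1(C)C(=O)CC[C@]2(C)C#N)O
F6 | step 6 | 2-(trimethylsilyl)ethyl (2Z)-2-methyl-3-{[(1S)-1-phenylethyl]amino}prop-2-enoate | C/C(C(=O)OCC[Si](C)(C)C)=C/N[C@@H](C)c1ccccc1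
F7 | step 6 | 2-(trimethylsilyl)ethyl (2S,6E,10R)-10-{[tert-butyl(dimethyl)silyl]oxy}-2,6,10-trimethyl-5-oxo-2-[(E)-{[(1S)-1-phenylethyl]imino}methyl]dodeca-6,11-dienoate | C[C@@H](c1ccccc1)/N=C/[C@](C)(CCC(=O)/C(C)=C/CC[C@](C)(C=C)O[Si](C)(C)C(C)(C)C)C(=O)OCC[Si](C)(C)C
F8 | step 10 | 2-(trimethylsilyl)ethyl (1S,4aS,5R,8aS)-5-[(3R)-3-{[tert-butyl(dimethyl)silyl]oxy}-3-methylpent-4-en-1-yl]-1,4a-dimethyl-4-oxo-6-[(tributylstannyl)methyl]-1,2,3,4,4a,5,8,8a-octahydronaphthalene-1-carboxylate | C=C[C@@](C)(CC[C@H]1C(C[Sn](CCCC)(CCCC)CCCC)=CC[C@H]2[C@]1(C)C(=O)CC[C@]2(C)C(=O)OCC[Si](C)(C)C)O[Si](C)(C)C(C)(C)C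
F9 | step 10 | 2-(trimethylsilyl)ethyl (1S,4aR,5S,8aS)-5-[(3R)-3-{[tert-butyl(dimethyl)silyl]oxy}-3-methylpent-4-en-1-yl]-1,4a-dimethyl-6-methylidene-4-oxodecahydronaphthalene-1-carboxylate | C=C[C@@](C)(CC[C@H]1C(=C)CC[C@H]2[C@]1(C)C(=O)CC[C@]2(C)C(=O)OCC[Si](C)(C)C)O[Si](C)(C)C(C)(C)C
A1 | direct plan | methyl (1S)-1,3-dimethylcyclohex-2-ene-1-carboxylate | CC1=C[C@](C)(CCC1)C(=O)OC
A2 | direct plan | 3-(benzyloxy)cyclobutan-1-one | O=C1CC(OCc2ccccc2)C1
A3 | direct plan | methyl (1S,4aR,8aS)-1,4a-dimethyl-6-oxo-1,2,3,4,4a,5,6,8a-octahydronaphthalene-1-carboxylate | O=C1C=C[C@H]2[C@](C1)(C)CCC[C@]2(C)C(=O)OC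
A4 | direct plan | (3R)-3-{[tert-butyl(dimethyl)silyl]oxy}-3-methylpent-4-en-1-yl trifluoromethanesulfonate | C=C[C@@](C)(CCOS(=O)(=O)C(F)(F)F)O[Si](C)(C)C(C)(C)C
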